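(The earlier runs and the new flask are calculated with made-up constants; scatter was added.)

**Reading a constant.** No constant was given for this flask, so I read the one that matters from the runs. The questions and charges were these.

| setting | beta | epsilon | theta | delta | eta |
|---|---|---|---|---|---|
| substrate | 0.600 M | 0.360 M | 0.600 M | 0.600 M | 0.600 M |
| free catalyst | 0.0600 M | 0.0600 M | 0.0900 M | 0.0600 M | 0.0600 M |
| target |  |  |  | 0.300 M |  |
| time |  |  |  |  | 8.8 min |

- beta run (time / min: [target] / M): 0.14: 0.011; 0.22: 0.018; 0.35: 0.039; 0.56: 0.056; 0.88: 0.076; 1.4: 0.106; 2.2: 0.136; 3.5: 0.164
- epsilon run (time / min: [target] / M): 0.14: 0.012; 0.22: 0.017; 0.35: 0.031; 0.56: 0.043; 0.88: 0.067; 1.4: 0.089; 2.2: 0.112; 3.5: 0.116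
- theta run (time / min: [target] / M): 0.14: 0.034; 0.22: 0.051; 0.35: 0.079; 0.56: 0.114; 0.88: 0.159; 1.4: 0.220; 2.2: 0.258; 3.5: 0.214
- delta run (time / min: [target] / M): 0.14: 0.296; 0.22: 0.293; 0.35: 0.292; 0.56: 0.280; 0.88: 0.279; 1.4: 0.266; 2.2: 0.249; 3.5: 0.225

(standard deviation of a reading: 0.003 M)

- Overall: substrate -> target, with free catalyst as catalyst.
- Constant volume, constant temperature.
- Bound and free are read together.
- An order is taken over about fifteen percent of the charge, up and down.

- order of the initial rate in [free catalyst], near the charge of the beta run, the rate being that where two percent of its substrate are target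
- order of the initial rate in [substrate], near the charge of the beta run, the rate being that where two percent of its substrate are target (one fixed amount of target, the same in the runs compared)
- target in the eta run at 8.8 min, as a share of the substrate charged

**Two orders.** I read mean rates from the start of each run. The beta run reached 0.056 M at 0.56 min, a mean rate r of 0.100 M min⁻¹, and the theta run reached a similar 0.051 M at 0.22 min, a mean rate of 0.232 M min⁻¹; these readings gave an order of 2.07 in free catalyst across that wide step. At 0.88 min the beta run stood at 0.076 M and the epsilon run at 0.067 M, which gave an order of 0.247 in substrate. I therefore took formation in the beta charge as roughly constant for my reckoning.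

**Target lifetime.** The delta run fell by 0.0211 M min⁻¹ around a mean of 0.261 M. I assumed that its formation, with the beta charge of substrate and catalyst, matched the beta rate. Loss was then that rate plus the fall. Taking loss as first order, the target lifetime τ, mean target divided by loss rate, was 2.15 min.

**The ladder.** At the first beta reading, 0.14 min, only 0.0651 lifetimes had passed. Next came τ: I reckoned that beta target climbed towards a balance level (a steady state) of 0.215 M, and its last reading, 0.164 M, stood lower than that. Slower still, the rate r, held constant, would use the eta charge in 6.00 min, which is longer than τ. As a crude step I cut formation off at that time and counted the remaining 1.30 lifetimes to 8.8 min as decay, which gave 9.15% for the eta run. The rate slows as substrate falls, so formation runs on past that cut, and I expected a share somewhat above this figure.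

**The forecast.** It gave orders of 2.5 and 0.1 and a share of 25%, holding that “target strongly inhibits its own formation and is also lost”.

**The result.** The flask gave orders of 2.7 and 0.20, and 11.7% in the eta run.

    free catalyst + substrate ⇌ catalyst-substrate complex, settled at all times (24.20 L mol⁻¹)
    catalyst-substrate complex + substrate ⇌ doubly bound catalyst, settled at all times (10.10 L mol⁻¹)
    doubly bound catalyst → target + catalyst-substrate complex (5.346 min⁻¹)
    target → decomposed product (0.4566 min⁻¹)
    free catalyst + impurity → spent catalyst

**The decay.** The step from target to decomposed product set the eta share: the eta run gave 11.7% with it and 94.0% without it. The asked time was 4.09 lifetimes. That ratio of shares corresponds to 2.08 lifetimes, as if the surviving target had aged 4.48 min. In the theta run, between 2.2 min and 3.5 min, τ gave a loss of 0.110 M min⁻¹ against a measured fall of 0.0338 M min⁻¹. The difference left theta formation of 0.0762 M min⁻¹ over that stretch.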